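**Retrosynthetic overview**
1. Target 27 ⇐ 22 by three late adjustments: ring-A dehydrogenation, kinetic protonation at C16, and Si→OH exchange at C6.
2. Key step: 22 ⇐ 20. One SmI2 operation makes C13–C14 (ketyl–olefin, ring C) and then C8–C15 (enolate acyl transfer, ring D). This builds the whole bicyclo[3.2.1]octane with its bridgehead OH.
3. 20 ⇐ aldehyde 16 + phenyl 2-diazopropanoate 19 (C15–C17). 16 ⇐ spiro dihydropyranone 9 + a C11–C13 Grignard reagent + one CH2 (C14).
4. 9 ⇐ formyl ketone 5 + (Z)-iodoacrylate 6 (C7–C9). The lactone closes when the formyl group (C20) is reduced.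
5. 5 ⇐ 4,4-dimethylcyclohexenone 1 by asymmetric conjugate addition. Ring order: A (bought) → δ-lactone → C and D together.

Assumption: atom labels C1–C20 are the kaurane numbers of the target (C6 = CH2OH carbon, C7 = lactone C=O, C20 = OCH2, C17 = methyl on C16). Compounds 1, 2, 6, 10, 17 and all named reagents are taken as catalogue chemicals.

**Step 1**
Reactants: 1 4,4-dimethylcyclohex-2-en-1-one; 2 (chloromethyl)dimethyl(phenyl)silane
Product: 5 (3S)-3-{[dimethyl(phenyl)silyl]methyl}-2-formyl-4,4-dimethylcyclohexan-1-one (C10 labile, mainly the hydroxymethylene enol), via Grignard reagent 3 (not isolated), via magnesium enolate 4 (not isolated)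
Conditions: 2, Mg, Et2O; CuBr·SMe2 (5 mol %), ferrocenyl diphosphine (TaniaPhos/Josiphos type, enantiomer giving 3S, 6 mol %), 1, Et2O, −60 °C; then HCO2CH2CF3, −78 → −20 °C; aq NH4Cl
Reagents that add atoms: 2,2,2-trifluoroethyl formate O=COCC(F)(F)F
Why: Cu-catalysed asymmetric conjugate addition of the Grignard reagent sets C5 under catalyst control, and the regiodefined magnesium enolate is trapped at C10 by a crossed Claisen formylation with a fast formyl donor before it can equilibrate to the less hindered C2 side.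

**Step 2**
Reactants: 5 formyl ketone; 6 ethyl (Z)-3-iodoacrylate
Product: 7 ethyl (Z)-3-[(1S,2R)-1-formyl-2-{[dimethyl(phenyl)silyl]methyl}-3,3-dimethyl-6-oxocyclohexyl]prop-2-enoate
Conditions: K2CO3, DMF, 0 °C → rt
Reagents that add atoms: none
Why: Nucleophilic vinylic substitution (addition–elimination) of the soft 1,3-dicarbonyl enolate on the β-iodoacrylate keeps the Z geometry, and the new bond forms anti to the pseudo-axial silylmethyl arm at C5, which sets the quaternary C10 with C9 trans and C20 cis to C6.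

**Step 3**
Reactants: 7 formyl enoate
Product: 9 (6S,11R)-11-{[dimethyl(phenyl)silyl]methyl}-10,10-dimethyl-2-oxaspiro[5.5]undec-4-ene-3,7-dione, via hydroxy ester 8 (not isolated)
Conditions: NaBH4 (0.5 equiv), MeOH–CH2Cl2, −78 °C; then warm to rt
Reagents that add atoms: none
Why: Chemoselective borohydride reduction takes only the aldehyde (the α-quaternary ketone and the enoate survive at −78 °C), and the alkoxide, held next to the ester by the Z alkene, closes the δ-lactone by transesterification without touching a stereocentre.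

**Step 4**
Reactants: 9 spiro dihydropyranone; 10 2-(2-bromoethyl)-1,3-dioxolane
Product: 13 4-[(dimethylamino)methyl]-5-[2-(1,3-dioxolan-2-yl)ethyl]-11-{[dimethyl(phenyl)silyl]methyl}-10,10-dimethyl-2-oxaspiro[5.5]undecane-3,7-dione (C9 as in 15, C8 epimer mixture), via dioxolanylethyl Grignard reagent 11 (not isolated), via silyl ketene acetal 12 (not isolated)
Conditions: 10, Mg, THF; CuBr·SMe2 (10 mol %), TMSCl, HMPA, THF, −78 °C, 9; then CH2=NMe2+ I−, CH2Cl2, rt; aq NaHCO3
Reagents that add atoms: N,N-dimethylmethyleneiminium iodide (Eschenmoser's salt) C[N+](C)=C.[I-]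
Why: Cu-catalysed, TMSCl-accelerated conjugate addition attacks C9 anti to the bulkier C5 branch of the neighbouring spiro centre (C11 ends cis to the C1 carbonyl), which sets C9, and the silyl ketene acetal is aminomethylated at C8 in a Mukaiyama–Mannich reaction.

**Step 5**
Reactants: 13 Mannich base
Product: 15 (5S,6S,11R)-5-[2-(1,3-dioxolan-2-yl)ethyl]-11-{[dimethyl(phenyl)silyl]methyl}-10,10-dimethyl-4-methylidene-2-oxaspiro[5.5]undecane-3,7-dione, via ammonium iodide 14 (not isolated)
Conditions: MeI, CH2Cl2, rt; then aq NaHCO3, rt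
Reagents that add atoms: none
Why: N-methylation followed by Hofmann-type E1cB β-elimination is the classical α-methylenation of lactones and removes the undefined C8 centre while C9 and C10 stay untouched.

**Step 6**
Reactants: 15 methylene lactone acetal
Product: 16 3-[(5S,6S,11R)-11-{[dimethyl(phenyl)silyl]methyl}-10,10-dimethyl-4-methylidene-3,7-dioxo-2-oxaspiro[5.5]undecan-5-yl]propanal
Conditions: 1 M HCl, THF, rt
Reagents that add atoms: water O
Why: Acid-catalysed acetal hydrolysis frees the C13 aldehyde under conditions that the aryl silane, the lactone and the acrylate unit tolerate.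

**Step 7**
Reactants: 17 phenyl propionate
Product: 19 phenyl 2-diazopropanoate, via trifluoroacetyl ester 18 (not isolated)
Conditions: LiHMDS, THF, −78 °C; CF3CO2CH2CF3, −78 °C; dil. HCl wash; then 4-AcNHC6H4SO2N3, Et3N, MeCN, rt
Reagents that add atoms: 4-acetamidobenzenesulfonyl azide CC(=O)Nc1ccc(cc1)S(=O)(=O)N=[N+]=[N-]
Why: Detrifluoroacetylative (Regitz-type) diazo transfer uses transient trifluoroacetyl activation so that the sulfonyl azide can deliver N2 to the α-carbon of a simple ester.

**Step 8**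
Reactants: 16 aldehyde; 19 phenyl 2-diazopropanoate
Product: 20 phenyl 5-[(5S,6S,11R)-11-{[dimethyl(phenyl)silyl]methyl}-10,10-dimethyl-4-methylidene-3,7-dioxo-2-oxaspiro[5.5]undecan-5-yl]-2-methyl-3-oxopentanoate (C16 labile mixture)
Conditions: Sc(OTf)3 (5 mol %), CH2Cl2, −20 °C
Reagents that add atoms: none
Why: In this Lewis-acid-catalysed Roskamp-type homologation the diazo carbon adds to the aldehyde, which reacts far faster than the hindered ketone, and a 1,2-hydride shift with loss of N2 gives the α-methyl β-keto aryl ester.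

**Step 9**
Reactants: 20 β-keto aryl ester
Product: 22 (5R,8S,9S,10S,13S)-6-[dimethyl(phenyl)silyl]-13-hydroxy-1,15-dioxo-6,7-secokauran-7,20-olide (C16 epimer mixture), via samarium enolate alkoxide 21 (not isolated)
Conditions: SmI2 (2.5 equiv, 0.1 M in THF), no proton source, slow addition of 20 at −78 °C, then 0 °C; aq Rochelle salt
Reagents that add atoms: none
Why: Proposed new method: SmI2 reduces the chelating β-keto-ester carbonyl to a Sm(III) ketyl that adds 6-endo to the unhindered, polarity-matched CH2 terminus C14 of the α-methylene lactone through a chair with C10 and the branched C16 arm equatorial and the small ketyl oxygen axial (O13 cis to C10, sets C13); a second SmI2 converts the C8 radical into a regiodefined Sm(III) lactone enolate, which the tethered aryl ester can reach only on the face syn to H9, so an enolexo 5-exo-trig acyl transfer made irreversible by loss of phenoxide sets C8 and closes ring D; the closest known reaction types are SmI2 ketyl–olefin cyclisations of β-keto esters and SmI2 ketyl–olefin/enolate-aldol cascades on unsaturated lactones.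

**Step 10**
Reactants: 22 tetracycle
Product: 23 (5R,8S,9S,10S,13S)-6-[dimethyl(phenyl)silyl]-13-hydroxy-1,15-dioxo-6,7-secokaur-2-en-7,20-olide (C16 epimer mixture)
Conditions: Pd(TFA)2 (10 mol %), DMSO (20 mol %), O2 (1 atm), AcOH, 80 °C
Reagents that add atoms: none
Why: Aerobic Pd(II)-catalysed α,β-dehydrogenation (Pd enolate, then β-hydride elimination) acts on the C1 cyclohexanone, whose only enolisable side is the C2–C3 CH2–CH2 unit and whose gem-dimethyl group blocks over-oxidation, whereas the C15 ketone offers only a hindered tertiary α-C–H.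

**Step 11**
Reactants: 23 enone
Product: 25 (5R,8S,9S,10S,13S,16R)-6-[dimethyl(phenyl)silyl]-13-hydroxy-1,15-dioxo-6,7-secokaur-2-en-7,20-olide, via dilithium enolate alkoxide 24 (not isolated)
Conditions: LiHMDS (2.3 equiv), THF, −78 °C; then AcOH (excess) in THF, −78 °C
Reagents that add atoms: none
Why: In this deprotonation–kinetic protonation C16–H is the only enolisable C–H in the molecule, so both epimers converge on one enolate, which takes the proton on the open exo face (syn to the C14 bridge) and pushes the methyl group endo to give 16R.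

**Step 12**
Reactants: 25 silane
Product: 27 target CNP0533761.1, (5R,8S,9S,10S,13S,16R)-6,13-dihydroxy-1,15-dioxo-6,7-secokaur-2-en-7,20-olide, via acetoxysilane 26 (not isolated)
Conditions: Hg(OAc)2 (1.2 equiv), AcOOH (32 % in AcOH), NaOAc, rt
Reagents that add atoms: peracetic acid CC(=O)OO
Why: In this Fleming–Tamao oxidation, mercuridesilylation of the phenyl group makes silicon heteroatom-substituted and the peracid induces the C6 shift from Si to O; the electron-poor enone and the hindered ketones do not react, and the buffered medium at rt does not enolise C15/C16.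

**Compound list**
1 | 4,4-dimethylcyclohex-2-en-1-one | CC1(C)C=CC(=O)CC1 | starting material
2 | (chloromethyl)dimethyl(phenyl)silane | ClC[Si](C)(C)c1ccccc1 | starting material
3 | {[dimethyl(phenyl)silyl]methyl}magnesium chloride | Cl[Mg]C[Si](C)(C)c1ccccc1 | intermediate
4 | chloromagnesium C1=C10 enolate of the conjugate adduct | C1=C(O[Mg]Cl)CCC(C)(C)[C@H]1C[Si](C)(C)c1ccccc1 | intermediate
5 | (3S)-3-{[dimethyl(phenyl)silyl]methyl}-2-formyl-4,4-dimethylcyclohexan-1-one | O=CC1C(=O)CCC(C)(C)[C@H]1C[Si](C)(C)c1ccccc1 | intermediate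
6 | ethyl (Z)-3-iodoacrylate | CCOC(=O)/C=C\I | starting material
7 | ethyl (Z)-3-[(1S,2R)-1-formyl-2-{[dimethyl(phenyl)silyl]methyl}-3,3-dimethyl-6-oxocyclohexyl]prop-2-enoate | CCOC(=O)/C=C\[C@]1(C=O)C(=O)CCC(C)(C)[C@H]1C[Si](C)(C)c1ccccc1 | intermediate
8 | corresponding 1-(hydroxymethyl) (Z)-enoate | CCOC(=O)/C=C\[C@]1(CO)C(=O)CCC(C)(C)[C@H]1C[Si](C)(C)c1ccccc1 | intermediate
9 | (6S,11R)-11-{[dimethyl(phenyl)silyl]methyl}-10,10-dimethyl-2-oxaspiro[5.5]undec-4-ene-3,7-dione | O=C1C=C[C@]2(CO1)C(=O)CCC(C)(C)[C@H]2C[Si](C)(C)c1ccccc1 | intermediate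
10 | 2-(2-bromoethyl)-1,3-dioxolane | BrCCC1OCCO1 | starting material
11 | [2-(1,3-dioxolan-2-yl)ethyl]magnesium bromide | Br[Mg]CCC1OCCO1 | intermediate
12 | C7-O-trimethylsilyl ketene acetal of the C9 adduct | O1CCOC1CC[C@H]3[C@]2(COC(O[Si](C)(C)C)=C3)C(=O)CCC(C)(C)[C@H]2C[Si](C)(C)c1ccccc1 | intermediate
13 | C8-(dimethylaminomethyl) lactone (C8 mixture) | O1CCOC1CC[C@H]3[C@]2(COC(=O)C3CN(C)C)C(=O)CCC(C)(C)[C@H]2C[Si](C)(C)c1ccccc1 | intermediate
14 | C8-(trimethylammoniomethyl) lactone iodide | O1CCOC1CC[C@H]3[C@]2(COC(=O)C3C[N+](C)(C)C)C(=O)CCC(C)(C)[C@H]2C[Si](C)(C)c1ccccc1.[I-] | intermediate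
15 | (5S,6S,11R) α-methylene spiro lactone dioxolane | O1CCOC1CC[C@H]3[C@]2(COC(=O)C3=C)C(=O)CCC(C)(C)[C@H]2C[Si](C)(C)c1ccccc1 | intermediate
16 | (5S,6S,11R) α-methylene spiro lactone propanal | O=CCC[C@H]3[C@]2(COC(=O)C3=C)C(=O)CCC(C)(C)[C@H]2C[Si](C)(C)c1ccccc1 | intermediate
17 | phenyl propionate | CCC(=O)Oc1ccccc1 | starting material
18 | phenyl 4,4,4-trifluoro-2-methyl-3-oxobutanoate | CC(C(=O)C(F)(F)F)C(=O)Oc1ccccc1 | intermediate
19 | phenyl 2-diazopropanoate | CC(=[N+]=[N-])C(=O)Oc1ccccc1 | intermediate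
20 | phenyl 2-methyl-3-oxopentanoate carrying the spiro methylene lactone at C5 (C16 mixture) | CC(C(=O)Oc1ccccc1)C(=O)CC[C@H]3[C@]2(COC(=O)C3=C)C(=O)CCC(C)(C)[C@H]2C[Si](C)(C)c1ccccc1 | intermediate
21 | ring-C-closed Sm(III) C13 alkoxide / C8=C7 lactone enolate | CC(C(=O)Oc1ccccc1)[C@]1(O[Sm](I)I)CC[C@@H]2C(C1)=C(O[Sm](I)I)OC[C@]23C(=O)CCC(C)(C)[C@H]3C[Si](C)(C)c1ccccc1 | intermediate
22 | 6-silyl-13-hydroxy-1,15-dioxo-6,7-secokauran-7,20-olide (C16 mixture) | CC1C(=O)[C@]23C[C@@]1(O)CC[C@H]2[C@]1(COC3=O)C(=O)CCC(C)(C)[C@H]1C[Si](C)(C)c1ccccc1 | intermediate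
23 | 2-ene of 22 (C16 mixture) | CC1C(=O)[C@]23C[C@@]1(O)CC[C@H]2[C@]1(COC3=O)C(=O)C=CC(C)(C)[C@H]1C[Si](C)(C)c1ccccc1 | intermediate
24 | dilithium C15=C16 enolate / C13 alkoxide of 23 | CC1=C(O[Li])[C@]23C[C@@]1(O[Li])CC[C@H]2[C@]1(COC3=O)C(=O)C=CC(C)(C)[C@H]1C[Si](C)(C)c1ccccc1 | intermediate
25 | (16R) epimer of 23 | C[C@H]1C(=O)[C@]23C[C@@]1(O)CC[C@H]2[C@]1(COC3=O)C(=O)C=CC(C)(C)[C@H]1C[Si](C)(C)c1ccccc1 | intermediate
26 | C6 acetoxy(dimethyl)silane | C[C@H]1C(=O)[C@]23C[C@@]1(O)CC[C@H]2[C@]1(COC3=O)C(=O)C=CC(C)(C)[C@H]1C[Si](C)(C)OC(C)=O | intermediate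
27 | CNP0533761.1 | C[C@H]1C(=O)[C@]23C[C@@]1(O)CC[C@H]2[C@]1(COC3=O)C(=O)C=CC(C)(C)[C@H]1CO | target

**Step count**
Total step count: 12. Longest linear sequence: 11 (steps 1–6 and 8–12).

**Steps most likely to fail**

*Step 9.* The C8 enolate may be protonated by unreacted acidic 20 before the acyl transfer, or the ketyl may close with the wrong C13 orientation. The fallback sets out from 16 and returns at 22, and builds the two rings by polar chemistry.
- An NHC-catalysed intramolecular Stetter reaction of the aldehyde onto the methylene lactone gives the 13-oxo lactone F6.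
- The lithium enolate of 17 adds reversibly to the C13 ketone at −78 °C, and the aldolate lactonises to the spiro β-lactone F7.
- KHMDS then lets the C8 lactone enolate open the strained β-lactone at its acyl carbon to give 22.

*Step 2.* O-vinylation, deformylation, or loss of the Z geometry at a very crowded carbon could intervene. The fallback sets out from 5 and returns at 9.
- DABCO-catalysed Michael addition of 5 to ethyl propiolate gives the (E)-enoate aldehyde F4.
- NaBH4 gives the (E)-hydroxy enoate F5.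
- Sensitised photochemical E→Z isomerisation lets the Z isomer drain irreversibly into lactone 9.

*Step 1.* The enantioselectivity with a silylmethyl Grignard reagent next to a quaternary carbon is uncertain, and proton transfer may compete during the formyl trapping. The fallback sets out from 1 and 3 and returns at 5.
- Transmetallation of 3 with ZnCl2 gives bis{[dimethyl(phenyl)silyl]methyl}zinc F1.
- F1 adds to 1 under Cu(OTf)2/phosphoramidite catalysis, and TMSOTf trapping gives the isolable silyl enol ether F2.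
- A Mukaiyama-type reaction of F2 with trimethyl orthoformate and BF3·OEt2 gives the β-keto dimethyl acetal F3.
- Mild acid hydrolysis of F3 gives 5.

**Further compounds**
F1 | step 1 | bis{[dimethyl(phenyl)silyl]methyl}zinc | C[Si](C)(C[Zn]C[Si](C)(C)c1ccccc1)c1ccccc1
F2 | step 1 | (3S) C1=C10 trimethylsilyl enol ether of the conjugate adduct | C1=C(O[Si](C)(C)C)CCC(C)(C)[C@H]1C[Si](C)(C)c1ccccc1
F3 | step 1 | (3S)-2-(dimethoxymethyl)-3-{[dimethyl(phenyl)silyl]methyl}-4,4-dimethylcyclohexan-1-one | COC(OC)C1C(=O)CCC(C)(C)[C@H]1C[Si](C)(C)c1ccccc1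
F4 | step 2 | (E) isomer of 7 | CCOC(=O)/C=C/[C@]1(C=O)C(=O)CCC(C)(C)[C@H]1C[Si](C)(C)c1ccccc1
F5 | step 2 | (E) isomer of 8 | CCOC(=O)/C=C/[C@]1(CO)C(=O)CCC(C)(C)[C@H]1C[Si](C)(C)c1ccccc1
F6 | step 9 | ring-C-closed 13-oxo lactone (C8-H, epimerisable) | O=C1CC[C@@H]2C(C1)C(=O)OC[C@]23C(=O)CCC(C)(C)[C@H]3C[Si](C)(C)c1ccccc1
F7 | step 9 | C13 spiro β-lactone (O13 cis to C10, C16 mixture) | CC1C(=O)O[C@]12CC[C@@H]3C(C2)C(=O)OC[C@]34C(=O)CCC(C)(C)[C@H]4C[Si](C)(C)c1ccccc1
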